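**Plan**

1. Numbering: furanone O1, C2 (C=O), C3 (Me), C4 (OH), C5; chain C6 (ylidene CH), C7 (methyl-bearing stereocentre) on to C18 (CH2 on the furan). The enabling feature is the tetronic acid ring O1–C2–C3–C4–C5: its C3–C4 bond is an enolate-to-ester bond, and its exocyclic C5=C6 alkene (C7 cis to C4) can be carried in as a geometry-defined enol ester.
2. Retrosynthetic cuts, in order: C3–C4 (Dieckmann closure, last step); O1–C5 (copper-catalysed coupling of propanoate with an alkenyl iodide); C4–C5 and C5–C6 (Corey–Fuchs homologation and carboxylation of a C6 aldehyde); C12–C13 (alkenylalane plus allylic chloride); C13–C14 (formaldehyde); C8–C9 and C17–C18 (copper-catalysed couplings of one C4 alkynyl Grignard reagent, made once and used twice).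
3. Forward order: the chain is joined first. Furan piece 9 (C13–C18) and alkyne 15 (C6–C12) are united at C12–C13, C6 is homologated to ynoate 22, C5 is oxygenated via stannane 23 and iodide 24, and the only ring made in the route, the furanone, closes last.
4. Stereochemistry: C7 comes from the (R)-Roche ester and is never broken. The C11=C12 and C14=C15 E geometries come from syn carboalumination. The C5=C6 E geometry comes from syn hydrostannation of 22 followed by retentive Sn→I and I→O exchanges, and the ring closure does not touch it.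

Key step: step 20

Assumption: the 4-hydroxyfuran-2(5H)-one tautomer drawn in the target SMILES is the form isolated after acidic work-up; the labile bromide 2 is used as a freshly made solution, and Grignard reagent 4 is kept under argon as a titrated THF stock solution that serves steps 3 and 10.

**Route**

Step 1
Reactants: 1 furan-3-ylmethanol
Product: 2 3-(bromomethyl)furan
Conditions: PBr3 (0.4 equiv), pyridine (cat.), Et2O, −10 → 0 °C; used at once as an ether solution
Reagents that add atoms: phosphorus tribromide, BrP(Br)Br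
Why: SN2 bromination of a primary furylmethyl alcohol through its phosphite ester is a standard halogenation, and the sensitive bromide is not stored.

Step 2
Reactants: 3 (4-bromobut-1-yn-1-yl)trimethylsilane
Product: 4 [4-(trimethylsilyl)but-3-yn-1-yl]magnesium bromide
Conditions: Mg turnings (1.5 equiv, activated with a crystal of I2), THF, slow addition, rt → 40 °C; decanted, titrated and kept under argon as a stock solution
Reagents that add atoms: magnesium, [Mg]
Why: Grignard formation by insertion of magnesium into the primary C–Br bond is routine for this homopropargylic bromide, since the silyl cap removes the acidic alkyne proton and slow addition limits Wurtz coupling.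

Step 3
Reactants: 2 3-(bromomethyl)furan; 4 [4-(trimethylsilyl)but-3-yn-1-yl]magnesium bromide
Product: 5 [5-(furan-3-yl)pent-1-yn-1-yl]trimethylsilane
Conditions: Li2CuCl4 (3 mol %), THF, −78 → 0 °C
Reagents that add atoms: none
Why: Copper-catalysed Grignard cross-coupling of a primary alkylmagnesium bromide with a reactive heteroarylmethyl bromide should form the C17–C18 bond, the silyl cap keeping the alkyne inert to the Grignard reagent.

Step 4
Reactants: 5 [5-(furan-3-yl)pent-1-yn-1-yl]trimethylsilane
Product: 6 3-(pent-4-yn-1-yl)furan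
Conditions: K2CO3 (cat.), MeOH, rt
Reagents that add atoms: none
Why: Carbonate-catalysed methanolysis of the alkynyl C–Si bond is the standard protodesilylation of a trimethylsilylalkyne and leaves the furan alone.

Step 5
Reactants: 6 3-(pent-4-yn-1-yl)furan
Product: 8 (2E)-6-(furan-3-yl)-3-methylhex-2-en-1-ol, via alkenylalane 7 (not isolated)
Conditions: AlMe3 (2 equiv), Cp2ZrCl2 (25 mol %), CH2Cl2, 0 °C → rt; then (CH2O)n, 0 °C → rt; aq. potassium sodium tartrate
Reagents that add atoms: trimethylaluminium, C[Al](C)C; formaldehyde (as paraformaldehyde), C=O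
Why: Zirconium-catalysed methylalumination (Negishi carboalumination) adds Me and Al syn across the terminal alkyne with Al on the terminal carbon, and hydroxymethylation of the alkenylalane with retention fixes the C14=C15 E geometry.

Step 6
Reactants: 8 (2E)-6-(furan-3-yl)-3-methylhex-2-en-1-ol
Product: 9 3-[(4E)-6-chloro-4-methylhex-4-en-1-yl]furan
Conditions: MsCl, LiCl, 2,4,6-collidine, DMF, 0 °C
Reagents that add atoms: lithium chloride, [Li+].[Cl-]
Why: Mesylation with in situ SN2 displacement by chloride is the standard conversion of prenyl-type alcohols into primary allylic chlorides without allylic transposition or loss of E geometry.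

Step 7
Reactants: 10 methyl (2R)-3-hydroxy-2-methylpropanoate
Product: 11 methyl (2R)-3-[(tert-butyldiphenylsilyl)oxy]-2-methylpropanoate
Conditions: TBDPSCl, imidazole, CH2Cl2, 0 °C → rt
Reagents that add atoms: tert-butyl(chloro)diphenylsilane, CC(C)(C)[Si](Cl)(c1ccccc1)c1ccccc1
Why: Routine silylation of the primary hydroxyl gives an ether that tolerates hydride, Grignard, alane and carbonate conditions and resists 1,3-silyl migration, so the future C7 centre cannot be scrambled.

Step 8
Reactants: 11 methyl (2R)-3-[(tert-butyldiphenylsilyl)oxy]-2-methylpropanoate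
Product: 12 (2S)-3-[(tert-butyldiphenylsilyl)oxy]-2-methylpropan-1-ol
Conditions: i-Bu2AlH (2.5 equiv), CH2Cl2, −78 → 0 °C; aq. potassium sodium tartrate
Reagents that add atoms: none
Why: Hydride reduction of the ester to the primary alcohol with excess DIBAL-H is standard and does not touch the stereocentre (the descriptor changes only by priority).

Step 9
Reactants: 12 (2S)-3-[(tert-butyldiphenylsilyl)oxy]-2-methylpropan-1-ol
Product: 13 (2R)-3-[(tert-butyldiphenylsilyl)oxy]-2-methylpropyl 4-methylbenzenesulfonate
Conditions: TsCl, Et3N, DMAP (cat.), CH2Cl2, 0 °C → rt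
Reagents that add atoms: 4-methylbenzenesulfonyl chloride, Cc1ccc(cc1)S(Cl)(=O)=O
Why: Sulfonylation of a primary alcohol is routine and installs the leaving group for the sp3–sp3 coupling.

Step 10
Reactants: 13 (2R)-3-[(tert-butyldiphenylsilyl)oxy]-2-methylpropyl 4-methylbenzenesulfonate; 4 [4-(trimethylsilyl)but-3-yn-1-yl]magnesium bromide
Product: 14 tert-butyl{[(2S)-2-methyl-7-(trimethylsilyl)hept-6-yn-1-yl]oxy}diphenylsilane
Conditions: Li2CuCl4 (5 mol %), THF, −78 °C → rt
Reagents that add atoms: none
Why: Copper-catalysed coupling of an alkyl Grignard reagent with a primary tosylate is a well-used way to extend Roche-ester-derived chains; it forms C8–C9 without touching the adjacent stereocentre.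

Step 11
Reactants: 14 tert-butyl{[(2S)-2-methyl-7-(trimethylsilyl)hept-6-yn-1-yl]oxy}diphenylsilane
Product: 15 tert-butyl{[(2S)-2-methylhept-6-yn-1-yl]oxy}diphenylsilane
Conditions: K2CO3 (cat.), MeOH–THF, rt
Reagents that add atoms: none
Why: Protodesilylation of the alkynylsilane by carbonate in methanol is selective, the hindered primary TBDPS ether being stable under these conditions.

Step 12
Reactants: 15 tert-butyl{[(2S)-2-methylhept-6-yn-1-yl]oxy}diphenylsilane; 9 3-[(4E)-6-chloro-4-methylhex-4-en-1-yl]furan
Product: 17 tert-butyl{[(2S,6E,9E)-13-(furan-3-yl)-2,6,10-trimethyltrideca-6,9-dien-1-yl]oxy}diphenylsilane, via alkenylalane 16 (not isolated)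
Conditions: AlMe3 (2 equiv), Cp2ZrCl2 (25 mol %), CH2Cl2, 0 °C → rt; volatiles removed; then 9, Pd(PPh3)4 (5 mol %), THF, rt; aq. potassium sodium tartrate
Reagents that add atoms: trimethylaluminium, C[Al](C)C
Why: A second Negishi carboalumination gives the (E)-alkenylalane by syn addition, and its cross-coupling with the allylic chloride under zerovalent palladium catalysis joins C12 to the primary allylic carbon C13 with retention of both alkene geometries, the established route to 1,4-dienes; C11=C12 is set E here.

Step 13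
Reactants: 17 tert-butyl{[(2S,6E,9E)-13-(furan-3-yl)-2,6,10-trimethyltrideca-6,9-dien-1-yl]oxy}diphenylsilane
Product: 18 (2S,6E,9E)-13-(furan-3-yl)-2,6,10-trimethyltrideca-6,9-dien-1-ol
Conditions: Bu4NF, THF, 0 °C → rt
Reagents that add atoms: none
Why: Fluoride cleavage of the silyl ether is routine and compatible with the furan and the skipped diene.

Step 14
Reactants: 18 (2S,6E,9E)-13-(furan-3-yl)-2,6,10-trimethyltrideca-6,9-dien-1-ol
Product: 19 (2S,6E,9E)-13-(furan-3-yl)-2,6,10-trimethyltrideca-6,9-dienal
Conditions: Dess–Martin periodinane, CH2Cl2, 0 °C → rt; used without storage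
Reagents that add atoms: none
Why: Dess–Martin oxidation gives the aldehyde under near-neutral conditions that should neither epimerise the α-methyl centre nor oxidise the furan.

Step 15
Reactants: 19 (2S,6E,9E)-13-(furan-3-yl)-2,6,10-trimethyltrideca-6,9-dienal
Product: 20 3-[(4E,7E,12S)-14,14-dibromo-4,8,12-trimethyltetradeca-4,7,13-trien-1-yl]furan
Conditions: CBr4, PPh3, Et3N, CH2Cl2, 0 °C
Reagents that add atoms: tetrabromomethane, BrC(Br)(Br)Br
Why: First stage of the Corey–Fuchs reaction, a Wittig-type dibromomethylenation by the ylide formed from CBr4 and PPh3, with Et3N buffering the acid-sensitive furan and diene.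

Step 16
Reactants: 20 3-[(4E,7E,12S)-14,14-dibromo-4,8,12-trimethyltetradeca-4,7,13-trien-1-yl]furan
Product: 22 methyl (4S,8E,11E)-15-(furan-3-yl)-4,8,12-trimethylpentadeca-8,11-dien-2-ynoate, via lithium acetylide 21 (not isolated)
Conditions: n-BuLi (2.05 equiv), THF, −78 °C; then ClCO2Me, −78 → −20 °C
Reagents that add atoms: methyl chloroformate, COC(=O)Cl
Why: Second stage of the Corey–Fuchs reaction: bromine–lithium exchange and elimination give the lithium acetylide, which is C-acylated by the chloroformate; at −78 °C with two equivalents of base the furan C–H bonds and the propargylic stereocentre should stay untouched.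

Step 17
Reactants: 22 methyl (4S,8E,11E)-15-(furan-3-yl)-4,8,12-trimethylpentadeca-8,11-dien-2-ynoate
Product: 23 methyl (2E,4S,8E,11E)-15-(furan-3-yl)-4,8,12-trimethyl-2-(tributylstannyl)pentadeca-2,8,11-trienoate
Conditions: Bu3SnH (slow addition), Pd(PPh3)4 (3 mol %), THF, 0 °C → rt
Reagents that add atoms: tributylstannane, CCCC[SnH](CCCC)CCCC
Why: Palladium-catalysed hydrostannation of a 2-alkynoate is a syn addition that puts tin on the α-carbon (C5) and hydrogen on C6, so C7 and the ester carbon end up cis; isolated trisubstituted alkenes and the furan do not react.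

Step 18
Reactants: 23 methyl (2E,4S,8E,11E)-15-(furan-3-yl)-4,8,12-trimethyl-2-(tributylstannyl)pentadeca-2,8,11-trienoate
Product: 24 methyl (2E,4S,8E,11E)-15-(furan-3-yl)-2-iodo-4,8,12-trimethylpentadeca-2,8,11-trienoate
Conditions: I2 (1.05 equiv), CH2Cl2, 0 °C, dark; aq. Na2S2O3
Reagents that add atoms: iodine, II
Why: Iododestannylation is an ipso electrophilic substitution at the alkenyl carbon that proceeds with retention of geometry and should outpace any reaction of iodine with the trisubstituted alkenes or the furan at 0 °C.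

Step 19
Reactants: 24 methyl (2E,4S,8E,11E)-15-(furan-3-yl)-2-iodo-4,8,12-trimethylpentadeca-2,8,11-trienoate; 25 propanoic acid
Product: 26 methyl (2E,4S,8E,11E)-15-(furan-3-yl)-4,8,12-trimethyl-2-(propanoyloxy)pentadeca-2,8,11-trienoate
Conditions: CuI (20 mol %), 3,4,7,8-tetramethyl-1,10-phenanthroline (40 mol %), Cs2CO3, toluene, 60 °C, dark
Reagents that add atoms: none
Why: Ullmann-type C–O coupling of an alkenyl iodide with a carboxylate under monovalent copper catalysis (O-vinylation of a carboxylic acid) proceeds by oxidative addition and reductive elimination at the sp2 carbon with retention, so the enol propanoate should keep C7 cis to the ester carbon.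

Step 20
Reactants: 26 methyl (2E,4S,8E,11E)-15-(furan-3-yl)-4,8,12-trimethyl-2-(propanoyloxy)pentadeca-2,8,11-trienoate
Product: 28 (5E)-5-[(2S,6E,9E)-13-(furan-3-yl)-2,6,10-trimethyltrideca-6,9-dien-1-ylidene]-4-hydroxy-3-methylfuran-2(5H)-one, via lithium tetronate 27 (not isolated)
Conditions: LiN(SiMe3)2 (2.2 equiv), THF, −78 → −40 °C; then cold 0.5 M HCl, dim light
Reagents that add atoms: none
Why: The amide base removes a proton from the propanoyl CH2 (C3) and the ester enolate adds to the neighbouring methyl ester carbonyl (C4); loss of methoxide and deprotonation of the resulting 1,3-dicarbonyl give the lithium tetronate, which is protonated on work-up. The closest known reaction type is the Dieckmann (intramolecular Claisen) condensation of 2-acyloxy esters and 2-acyloxy-2-alkenoates to tetronic acids and 5-ylidene tetronic acids with lithium amide bases. The furanone ring closes at C3–C4 in a 5-exo-trig mode, whereas the competing Michael closure onto C6 would be 5-endo-trig and is disfavoured. No stereocentre is formed, and C7 and the three alkene geometries are carried through. The step needs α-deprotonation of the propanoate in preference to γ-deprotonation at C7, and cyclisation faster than E1cB fragmentation of the enol-ester enolate to methylketene; the hindered, weakly basic amide at −78 °C, the higher acidity of an enol-ester α-CH2 and the proximity of the ester carbonyl serve both. The C5=C6 E geometry is secured because the new bond is remote from the alkene and tetronate formation is irreversible, and the work-up is kept cold, brief and dim to avoid E-to-Z equilibration.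

**Compound list**

1 | furan-3-ylmethanol | OCc1ccoc1 | starting material
2 | 3-(bromomethyl)furan | BrCc1ccoc1 | intermediate
3 | (4-bromobut-1-yn-1-yl)trimethylsilane | C[Si](C)(C)C#CCCBr | starting material
4 | [4-(trimethylsilyl)but-3-yn-1-yl]magnesium bromide | C[Si](C)(C)C#CCC[Mg]Br | intermediate
5 | [5-(furan-3-yl)pent-1-yn-1-yl]trimethylsilane | C[Si](C)(C)C#CCCCc1ccoc1 | intermediate
6 | 3-(pent-4-yn-1-yl)furan | C#CCCCc1ccoc1 | intermediate
7 | [(1E)-5-(furan-3-yl)-2-methylpent-1-en-1-yl]dimethylalumane | C[Al](C)/C=C(\C)CCCc1ccoc1 | intermediate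
8 | (2E)-6-(furan-3-yl)-3-methylhex-2-en-1-ol | OC/C=C(\C)CCCc1ccoc1 | intermediate
9 | 3-[(4E)-6-chloro-4-methylhex-4-en-1-yl]furan | ClC/C=C(\C)CCCc1ccoc1 | intermediate
10 | methyl (2R)-3-hydroxy-2-methylpropanoate | COC(=O)[C@H](C)CO | starting material
11 | methyl (2R)-3-[(tert-butyldiphenylsilyl)oxy]-2-methylpropanoate | COC(=O)[C@H](C)CO[Si](c1ccccc1)(c1ccccc1)C(C)(C)C | intermediate
12 | (2S)-3-[(tert-butyldiphenylsilyl)oxy]-2-methylpropan-1-ol | OC[C@H](C)CO[Si](c1ccccc1)(c1ccccc1)C(C)(C)C | intermediate
13 | (2R)-3-[(tert-butyldiphenylsilyl)oxy]-2-methylpropyl 4-methylbenzenesulfonate | Cc1ccc(cc1)S(=O)(=O)OC[C@H](C)CO[Si](c1ccccc1)(c1ccccc1)C(C)(C)C | intermediate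
14 | tert-butyl{[(2S)-2-methyl-7-(trimethylsilyl)hept-6-yn-1-yl]oxy}diphenylsilane | C[Si](C)(C)C#CCCC[C@H](C)CO[Si](c1ccccc1)(c1ccccc1)C(C)(C)C | intermediate
15 | tert-butyl{[(2S)-2-methylhept-6-yn-1-yl]oxy}diphenylsilane | C#CCCC[C@H](C)CO[Si](c1ccccc1)(c1ccccc1)C(C)(C)C | intermediate
16 | {(1E,6S)-7-[(tert-butyldiphenylsilyl)oxy]-2,6-dimethylhept-1-en-1-yl}dimethylalumane | C[Al](C)/C=C(\C)CCC[C@H](C)CO[Si](c1ccccc1)(c1ccccc1)C(C)(C)C | intermediate
17 | tert-butyl{[(2S,6E,9E)-13-(furan-3-yl)-2,6,10-trimethyltrideca-6,9-dien-1-yl]oxy}diphenylsilane | CC(C)(C)[Si](c1ccccc1)(c1ccccc1)OC[C@@H](C)CCC/C(C)=C/C/C=C(\C)CCCc1ccoc1 | intermediate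
18 | (2S,6E,9E)-13-(furan-3-yl)-2,6,10-trimethyltrideca-6,9-dien-1-ol | OC[C@@H](C)CCC/C(C)=C/C/C=C(\C)CCCc1ccoc1 | intermediate
19 | (2S,6E,9E)-13-(furan-3-yl)-2,6,10-trimethyltrideca-6,9-dienal | O=C[C@@H](C)CCC/C(C)=C/C/C=C(\C)CCCc1ccoc1 | intermediate
20 | 3-[(4E,7E,12S)-14,14-dibromo-4,8,12-trimethyltetradeca-4,7,13-trien-1-yl]furan | BrC(Br)=C[C@@H](C)CCC/C(C)=C/C/C=C(\C)CCCc1ccoc1 | intermediate
21 | [(3S,7E,10E)-14-(furan-3-yl)-3,7,11-trimethyltetradeca-7,10-dien-1-yn-1-yl]lithium | [Li]C#C[C@@H](C)CCC/C(C)=C/C/C=C(\C)CCCc1ccoc1 | intermediate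
22 | methyl (4S,8E,11E)-15-(furan-3-yl)-4,8,12-trimethylpentadeca-8,11-dien-2-ynoate | COC(=O)C#C[C@@H](C)CCC/C(C)=C/C/C=C(\C)CCCc1ccoc1 | intermediate
23 | methyl (2E,4S,8E,11E)-15-(furan-3-yl)-4,8,12-trimethyl-2-(tributylstannyl)pentadeca-2,8,11-trienoate | COC(=O)/C(=C\[C@@H](C)CCC/C(C)=C/C/C=C(\C)CCCc1ccoc1)[Sn](CCCC)(CCCC)CCCC | intermediate
24 | methyl (2E,4S,8E,11E)-15-(furan-3-yl)-2-iodo-4,8,12-trimethylpentadeca-2,8,11-trienoate | COC(=O)/C(I)=C\[C@@H](C)CCC/C(C)=C/C/C=C(\C)CCCc1ccoc1 | intermediate
25 | propanoic acid | CCC(=O)O | starting material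
26 | methyl (2E,4S,8E,11E)-15-(furan-3-yl)-4,8,12-trimethyl-2-(propanoyloxy)pentadeca-2,8,11-trienoate | COC(=O)/C(=C\[C@@H](C)CCC/C(C)=C/C/C=C(\C)CCCc1ccoc1)OC(=O)CC | intermediate
27 | lithium (5E)-5-[(2S,6E,9E)-13-(furan-3-yl)-2,6,10-trimethyltrideca-6,9-dien-1-ylidene]-3-methyl-2-oxo-2,5-dihydrofuran-4-olate | CC1=C(O[Li])/C(=C\[C@@H](C)CCC/C(C)=C/C/C=C(\C)CCCc2ccoc2)OC1=O | intermediate
28 | (5E)-5-[(2S,6E,9E)-13-(furan-3-yl)-2,6,10-trimethyltrideca-6,9-dien-1-ylidene]-4-hydroxy-3-methylfuran-2(5H)-one | CC1=C(O)/C(=C\[C@@H](C)CCC/C(C)=C/C/C=C(\C)CCCc2ccoc2)OC1=O | target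

**Step count**

Total: 20 steps. Longest linear sequence: 14 steps (10 to 28, steps 7–20). The furan piece 9 is made in a five-step branch (steps 1 and 3–6) and joins at step 12; Grignard reagent 4 (step 2) feeds both branches.

**Steps most likely to fail**

Step 19. The alkenylcopper intermediate formed from the α-iodo enoate may lose its geometry through an allenoate-type form, or be reduced or homocoupled, before the C–O bond forms; warm carbonate may also isomerise the product. The fallback sets out from aldehyde 19 and returns at 26, making the C5=C6 bond and the enol ester together by a Still–Gennari-type Horner–Wadsworth–Emmons olefination. Purchased methyl bis(2,2,2-trifluoroethyl)phosphonoacetate would be converted by diazo transfer (4-acetamidobenzenesulfonyl azide, DBU, MeCN) into methyl 2-[bis(2,2,2-trifluoroethoxy)phosphoryl]-2-diazoacetate F1. O–H insertion into propanoic acid 25 catalysed by Rh2(OAc)4 should then give methyl 2-[bis(2,2,2-trifluoroethoxy)phosphoryl]-2-(propanoyloxy)acetate F2. Its potassium anion (KN(SiMe3)2, 18-crown-6, THF, −78 °C) is expected, by analogy with α-alkyl and α-halo reagents of this type, to condense with 19 mainly to the isomer with the ester cis to the chain, which is 26. The other isomer would be removed by chromatography, so the geometry would then rest on kinetic selectivity and separation; steps 15–18 would be bypassed as well.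

Step 20. The enol-ester enolate may fragment to methylketene and an α-keto ester enolate, or the base may remove the γ-proton at C7, with loss of configuration and of the C5=C6 geometry. The fallback sets out from aldehyde 19 and returns at the target 28, attaching the chain to a preformed ring. Purchased 4-methoxy-3-methylfuran-2(5H)-one is lithiated at C5 (LiN(i-Pr)2, THF, −78 °C) and added to 19 to give 5-[(2S,6E,9E)-13-(furan-3-yl)-1-hydroxy-2,6,10-trimethyltrideca-6,9-dien-1-yl]-4-methoxy-3-methylfuran-2(5H)-one F3. Mesylation (MsCl, Et3N) gives (2S,6E,9E)-13-(furan-3-yl)-1-(3-methoxy-4-methyl-5-oxo-2,5-dihydrofuran-2-yl)-2,6,10-trimethyltrideca-6,9-dien-1-yl methanesulfonate F4. Elimination with DBU should give mainly (5Z)-5-[(2S,6E,9E)-13-(furan-3-yl)-2,6,10-trimethyltrideca-6,9-dien-1-ylidene]-4-methoxy-3-methylfuran-2(5H)-one F5. O-Demethylation with sodium propane-1-thiolate in DMF would give (5Z)-5-[(2S,6E,9E)-13-(furan-3-yl)-2,6,10-trimethyltrideca-6,9-dien-1-ylidene]-4-hydroxy-3-methylfuran-2(5H)-one F6. Irradiation should set up a Z/E mixture from which 28 is separated and the Z isomer recycled. In this contingency the geometry is no longer preset but rests on photoequilibration and separation.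

Step 16. Butyllithium may deprotonate the furan α-C–H bonds or add to the ynoate as it forms. The fallback sets out from aldehyde 19 and returns at 22 without any alkyllithium, also bypassing step 15. Ohira–Bestmann homologation (dimethyl (1-diazo-2-oxopropyl)phosphonate, K2CO3, MeOH, 0 °C → rt) should give 3-[(4E,7E,12S)-4,8,12-trimethyltetradeca-4,7-dien-13-yn-1-yl]furan F7. Deprotonation with EtMgBr (THF, 0 °C → rt) gives [(3S,7E,10E)-14-(furan-3-yl)-3,7,11-trimethyltetradeca-7,10-dien-1-yn-1-yl]magnesium bromide F8, which is acylated with ClCO2Me to 22.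

**Further compounds**

F1 | step 19 | methyl 2-[bis(2,2,2-trifluoroethoxy)phosphoryl]-2-diazoacetate | COC(=O)C(=[N+]=[N-])P(=O)(OCC(F)(F)F)OCC(F)(F)F
F2 | step 19 | methyl 2-[bis(2,2,2-trifluoroethoxy)phosphoryl]-2-(propanoyloxy)acetate | CCC(=O)OC(C(=O)OC)P(=O)(OCC(F)(F)F)OCC(F)(F)F
F3 | step 20 | 5-[(2S,6E,9E)-13-(furan-3-yl)-1-hydroxy-2,6,10-trimethyltrideca-6,9-dien-1-yl]-4-methoxy-3-methylfuran-2(5H)-one | COC1=C(C)C(=O)OC1C(O)[C@@H](C)CCC/C(C)=C/C/C=C(\C)CCCc2ccoc2
F4 | step 20 | (2S,6E,9E)-13-(furan-3-yl)-1-(3-methoxy-4-methyl-5-oxo-2,5-dihydrofuran-2-yl)-2,6,10-trimethyltrideca-6,9-dien-1-yl methanesulfonate | COC1=C(C)C(=O)OC1C(OS(C)(=O)=O)[C@@H](C)CCC/C(C)=C/C/C=C(\C)CCCc2ccoc2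
F5 | step 20 | (5Z)-5-[(2S,6E,9E)-13-(furan-3-yl)-2,6,10-trimethyltrideca-6,9-dien-1-ylidene]-4-methoxy-3-methylfuran-2(5H)-one | COC1=C(C)C(=O)O/C1=C\[C@@H](C)CCC/C(C)=C/C/C=C(\C)CCCc2ccoc2
F6 | step 20 | (5Z)-5-[(2S,6E,9E)-13-(furan-3-yl)-2,6,10-trimethyltrideca-6,9-dien-1-ylidene]-4-hydroxy-3-methylfuran-2(5H)-one | CC1=C(O)/C(=C/[C@@H](C)CCC/C(C)=C/C/C=C(\C)CCCc2ccoc2)OC1=O
F7 | step 16 | 3-[(4E,7E,12S)-4,8,12-trimethyltetradeca-4,7-dien-13-yn-1-yl]furan | C#C[C@@H](C)CCC/C(C)=C/C/C=C(\C)CCCc1ccoc1
F8 | step 16 | [(3S,7E,10E)-14-(furan-3-yl)-3,7,11-trimethyltetradeca-7,10-dien-1-yn-1-yl]magnesium bromide | Br[Mg]C#C[C@@H](C)CCC/C(C)=C/C/C=C(\C)CCCc1ccoc1
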